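In the south-east run J rises to 30% at 20.0 h and then falls while Q keeps growing; the new flask holds more X than that run and is followed up to 2.0 d.

all flasks: Z 0.50 M
- south-east: X 0.17 M; run made earlier
- south-west: X 0.38 M; run made earlier
- flask: X 0.250 M; time 2.0 d

| run | time / h | J / % | Q / % | Z / % |
|---|---|---|---|---|
| south-east | 4.00 | 14 | 1 | 48 |
| south-east | 6.00 | 18 | 4 | 40 |
| south-east | 10.0 | 27 | 13 | 27 |
| south-east | 20.0 | 30 | 28 | 11 |
| south-east | 30.0 | 22 | 40 | 7 |
| south-east | 50.0 | 8 | 56 | 0 |
| south-west | 4.00 | 5 | 0 | 17 |
| south-west | 6.00 | 13 | 0 | 14 |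
| south-west | 10.0 | 10 | 3 | 5 |
| south-west | 20.0 | 9 | 5 | 2 |
| south-west | 30.0 | 5 | 16 | 3 |
| south-west | 50.0 | 8 | 23 | 0 |

(standard deviation of a reading: 2 percentage points)

* time, not beyond 2.0 d, at which the flask holds most J
* the amount of J, in percent of the Z charged, at that time
* earliest time at which at least nineteen twentieths of that best amount are there, in d
* latest time at which they still are, in d

- what may be going on: Z <-> D; D <-> L; J -> Q; Z + X -> G; D -> J

My first guess is that X is the limiting reagent of a quick Z + X → G, taking Z one to one. The share of Z open to J is then s = 1 − [X]/[Z], both at the start: 66.0% in the south-east run. But D and L might hold material back. At 20.0 h that run's Z, J and Q sum to 69.0%, near that share given the scatter, so I treat the south-east run as a plain chain, Z → J → Q, with two first-order rates read from it: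

kZ = ln(40% / 11%) / (20.0 h − 6.00 h) = 0.0922 h⁻¹

kJ = gain in Q / (mean J × time), from 10.0 h to 30.0 h = 0.0495 h⁻¹

Integrating dJ/dt = kZ[Z] − kJ[J] from zero and setting the slope to zero gives:

t* = ln(kZ/kJ) / (kZ − kJ) = 14.6 h

P = (kJ/kZ)^(kJ/(kZ − kJ)) = 48.6%

Call P the peak share: the part of the Z escaping X that stands as J at the top. Is it sound? For the south-east run P × s gives 32.1%, against the reading of 30%, though the same run supplied the rates, so this is a weak test. A second doubt is the clock, since X needs time too. At 4.00 h that run's Z reads 48%, already below its share, and that time is shorter than t*, so any delay from X looks small against t*, though my time may run slightly early.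

For the flask, s = 50.0%, so I commit to 24.3% at 0.608 d. The curvature at the top gives a band of 0.195 d either side, from 0.413 d to 0.803 d.

The forecast gives 22% at 0.55 d, with a band from 0.38 d to 0.76 d, taking “about 52% of the Z reaches J”, where I take s.

The flask gives 23.3% at 0.655 d, with the band from 0.475 d to 0.879 d.

    Z ⇌ D (K = 0.760, k = 0.0930 h⁻¹)
    D ⇌ L (K = 0.480, k = 0.270 h⁻¹)
    J → Q (k = 0.0510 h⁻¹)
    Z + X → G (k = 24.0 M⁻¹ h⁻¹)
    D → J (k = 1.70 h⁻¹)

At that best time the flask holds G at 50.0% and X at 0%. P × s put this flask at 24.3%. A neighbouring flask, the same but with 0.10 M of X, has a share of 80.0%, so P predicts 38.9%, and that neighbour reaches 37.2%.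

The earlier runs and the new flask come from a simulation with made-up constants; scatter was added.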